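# Proposed synthesis of CNP0151877.1 by ring-closing γ-alkoxyallylboration

Locants C2, C3, C3a, O4, C5, C6, C7, C7a and O1 are those of the furo[3,2-b]pyran-5-one core of the target throughout.

## Analysis of the target

- **Ring system.** The target is a cis-fused 2,3,3a,7a-tetrahydro-5H-furo[3,2-b]pyran-5-one. A tetrahydrofuran (O1, C2, C3, C3a, C7a) shares the C3a–C7a bond with an α,β-unsaturated δ-lactone (O4, C5=O, C6=C7).
- **Ring stereocentres.** The four centres are contiguous and all-cis (2S,3R,3aR,7aR). The C2 side chain, the C3 hydroxyl, the lactone oxygen on C3a and C7 on C7a lie on one face, the concave face of the bicycle. This is the thermodynamically least favourable arrangement and has to be made under kinetic control.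
- **Side chain.** C2 carries an (E)-alkene that leads to a benzoate-bearing carbon (S) and an acetate-bearing carbon (R), the two oxygens being anti.
- **Sensitive groups.** These are the unsaturated lactone (Michael acceptor, opened or isomerised by base), the allylic benzoate, the vicinal acetate/benzoate pair (acyl migration once a neighbouring hydroxyl is free) and the free C3 hydroxyl.
- **Difficulty.** Three problems dominate: the all-cis tetrasubstituted tetrahydrofuran, telling apart the four oxygenated carbons of a C2-symmetric C4 chiral-pool unit, and joining the ester-laden side chain late.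
- **Feature used.** C2 bears O1 and a vinyl-type group and its neighbour C3 a hydroxyl. This is the 1-alkoxyallyl carbinol pattern left when a γ-alkoxyallyl metal adds to an aldehyde. O1 is already bonded to C7a, and C7a–C3a–C3 is a tartrate-type chain, so the addition can be made intramolecular and the ring closed through the C2–C3 bond.

## Retrosynthetic reasoning

**Side-chain alkene.** The (E)-alkene between the carbon on C2 and the carbon next to the benzoate is cut first, giving the vinyl lactone 23 and the terminal alkene 31. Cutting here keeps all ester chemistry of the side chain away from the organometallic steps of the core and makes the route convergent. The forward reaction is a cross-metathesis that has to be E-selective and leave the conjugated lactone alone.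

**Lactone.** In 23 the O4–C5 acyl bond and the C6=C7 alkene are cut. This leads through the dihydroxy (Z)-enoate 22 and its acetonide 21 to aldehyde 19 and ylide 20. A Z-alkene next to a cis hydroxyl lactonises on its own, so the only demands are Z geometry and an intact C7a centre. Aldehyde 19 comes from the primary alcohol of acetonide 18, and 18 from triol 17, whose cis-3,4-diol is masked so that only C7 can be oxidised.

**C2–C3 bond (key disconnection).** Triol 17 is cut between C2 and C3, which leads to the open-chain hydroxy aldehyde 15. In 15 the O1 oxygen on C7a carries a (Z)-γ-boryl enol ether.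

- **What is gained.** One step builds the ring, one skeletal bond and the two hardest stereocentres, while C3a and C7a are bought from the chiral pool. C–O bond formation at C2 or C7a is not needed.
- **What the forward reaction must achieve.** It must give the 2,3-cis relationship, which follows from the Z geometry in a closed chair. It must also attack the aldehyde face that places the new C3 oxygen cis to the C3a oxygen.
- **Why the C3a hydroxyl is free.** The nucleophile is tied to C7a, so this face is decided only by the rotamer about C3–C3a. The rotamer needed has the carbonyl oxygen syn to the C3a oxygen. With a silyl ether on C3a that rotamer would be opposed by dipole repulsion and by crowding on the concave face. The C3a hydroxyl is therefore left free in 15, so that an O–H···O=C hydrogen bond holds exactly this rotamer.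

**Masking the aldehyde.** Aldehyde 15 is the open form of lactol 14, and 14 is released from its bis(trimethylsilyl) derivative 13. A lactol is the natural mask for an α-hydroxy aldehyde: it needs no oxidation in the presence of the boronate, and the two silyl groups fall off under acid too weak to touch the enol ether. The C–B bond of 13 is cut next, which leads to allyl ether 9 and borate ester 10. The forward reaction is an allyl ether lithiation and γ-borylation, whose chelated allyl anion fixes the Z geometry.

**Differentiating tartrate.** Ether 9 is traced through lactol diol 8 and silyl lactol 7 to lactone 6. Cutting the O-allyl bond gives hydroxy lactone 4 and imidate 5. Lactone 4 comes from diol ester 3 and this from the monosilyl tartrate 2, made from diethyl D-tartrate 1. The C2 symmetry of 1 means that the first silylation cannot give regioisomers. The free hydroxyl of 2 then directs reduction to its own ester, which becomes C7. The untouched ester becomes the lactone carbonyl (C3), the silylated oxygen is the C3a oxygen, and the lactone's free hydroxyl is the future O1. All four carbons are thus distinguished in two steps.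

**Side chain.** Alkene 31 is traced through alcohol 30 and silyl ether 29 to the anti alcohol 28. The bond between the carbinol carbon and the vinyl group is cut, giving aldehyde 27 and Grignard reagent 26. Aldehyde 27 comes from ester 25 and this from methyl (R)-lactate 24. The lactate supplies the acetate-bearing centre, and Felkin–Anh addition has to supply the benzoate-bearing one.

## Alternatives that were turned down

**Alternative 1: anodic Achmatowicz rearrangement.**
- **Disconnection.** The O4–C5 bond of the six-membered ring is cut and traced to a furan. The four carbons C5–C6–C7–C7a come from the furan ring of the furyl carbinol A1.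
- **Forward key step.** Bromide-mediated anodic oxidation of A1 in buffered aqueous acetonitrile rearranges it to the 6-hydroxy-2H-pyran-3(6H)-one A2.
- **For it.** The reaction is well behaved and uses no stoichiometric oxidant. The carbinol centre (C3a) is carried over unchanged. The whole unsaturated six-membered ring arrives at once, so no olefination is needed; on this point it is stronger than the chosen route.
- **Against it.** A2 has the wrong oxidation pattern: C7a is a ketone and C5 a lactol. Lactol oxidation, ketone reduction and a separate O1–C7a ring closure, which must deliver the concave cis fusion, would still follow. The key step creates no ring stereocentre that survives. A1 already carries the whole side chain, whose electron-rich (E)-alkene competes for the electrogenerated bromine. C2, C3 and C3a must all be set beforehand by additions that are no better controlled than those used here.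
- **Comparison.** The chosen route forms C2, C3 and the tetrahydrofuran in one step and keeps the side chain out of all oxidations of the core.

**Alternative 2: oxanorbornene ring-rearrangement metathesis.**
- **Disconnection.** The C6=C7 alkene and the C2 vinyl group are traced back to the strained alkene of the oxanorbornene A3, which bears endo acrylate and endo silyloxy groups.
- **Forward key step.** The second-generation Hoveyda–Grubbs catalyst opens the bicyclic alkene and closes the C7 alkylidene onto the acrylate to give A4.
- **For it.** On stereochemical security it is stronger than the chosen route. In A3 the two endo oxygens and the two bridgehead carbons are locked, so the all-cis array of A4 is automatic. The Z geometry of the lactone alkene is enforced by the ring. Only deprotection and the side-chain coupling remain after the key step, so it is also shorter there.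
- **Against it.** The endo,endo-diol behind A3 is a meso compound. Its two oxygens must be told apart and the absolute configuration introduced by a desymmetrisation, not taken from the chiral pool. The oxabicycle has to come from a [4+2] cycloaddition of a furan, which is reversible and favours exo adducts, whereas the endo diol is needed. The catalyst can also start at the acrylate or polymerise the strained alkene.
- **Comparison.** The chosen route offers absolute configuration bought with diethyl D-tartrate 1 and an unprotected, flexible intermediate 17. Its price is the facial question in step 8, which Alternative 2 does not have.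

**Alternative 3: iodoetherification of a deconjugated lactone.**
- **Disconnection.** The O1–C7a bond is cut.
- **Forward key step.** Iodine and mild base make the C2 hydroxyl of the β,γ-unsaturated lactone A5 add to C7a in a 5-exo closure, giving the iodo lactone A6. Elimination of hydrogen iodide then restores the conjugated alkene.
- **For it.** The closure is mild and late, and the tether favours the cis ring fusion. The side chain is already in place, so no late cross-metathesis is needed; on convergence it is as strong as or stronger than the chosen route.
- **Against it.** Only C7a is made. The three contiguous carbinol centres C2, C3 and C3a, the real difficulty, must already be present in an acyclic precursor. The β,γ-alkene of A5 slips into conjugation under the basic conditions. The side-chain alkene, flanked by the same C2 hydroxyl and by a participating benzoate, is a second site for the iodonium ion. A base-mediated elimination follows on a polyester.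
- **Comparison.** The chosen route spends its key step on building the stereocentres that Alternative 3 only consumes.

Key step: step 8

## Route

Remark on the chemistry: compounds 7, 8, 9 and 11–14 are mixtures at the anomeric carbon (the future C3) and are carried as such; this carbon becomes the aldehyde carbon of 15 and is set only in step 8.

Step 1
Reactants: 1 diethyl D-tartrate
Product: 2 diethyl (2S,3S)-2-[(tert-butyldimethylsilyl)oxy]-3-hydroxybutanedioate
Conditions: tBuMe2SiCl (1.05 equiv), imidazole, DMF, 0 °C to rt
Reagents that add atoms: tert-butyldimethylsilyl chloride, C[Si](C)(Cl)C(C)(C)C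
Why: Monosilylation of a C2-symmetric diol; either hydroxyl gives the same product and the first silyl group slows the second silylation, and no stereocentre is touched.

Step 2
Reactants: 2 diethyl (2S,3S)-2-[(tert-butyldimethylsilyl)oxy]-3-hydroxybutanedioate
Product: 4 2-O-(tert-butyldimethylsilyl)-D-threono-1,4-lactone, via diol ester 3 (not isolated)
Conditions: BH3·SMe2 (1.05 equiv), NaBH4 (5 mol%), THF, 0 °C to rt; MeOH; then TsOH (cat.), CH2Cl2, rt
Reagents that add atoms: none
Why: Hydroxyl-directed chemoselective borane reduction: the free hydroxyl forms an alkoxyborane that delivers hydride only to its own α-ester, so the ester next to the silyl ether survives; acid then closes the γ-lactone from the new primary alcohol (the secondary hydroxyl could only give a β-lactone). One operation thus distinguishes both termini and both carbinol oxygens of tartrate.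

Step 3
Reactants: 4 2-O-(tert-butyldimethylsilyl)-D-threono-1,4-lactone; 5 allyl 2,2,2-trichloroacetimidate
Product: 6 3-O-allyl-2-O-(tert-butyldimethylsilyl)-D-threono-1,4-lactone
Conditions: 5 (2 equiv), TfOH (5 mol%), cyclohexane/CH2Cl2, 0 °C to rt
Reagents that add atoms: allyl 2,2,2-trichloroacetimidate (5), C=CCOC(=N)C(Cl)(Cl)Cl
Why: Acid-catalysed O-alkylation with a trichloroacetimidate; it avoids the base that would epimerise the β-hydroxy lactone or make the silyl group migrate.

Step 4
Reactants: 6 3-O-allyl-2-O-(tert-butyldimethylsilyl)-D-threono-1,4-lactone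
Product: 7 3-O-allyl-2-O-(tert-butyldimethylsilyl)-D-threofuranose
Conditions: iBu2AlH (1.2 equiv), CH2Cl2, −78 °C; aq. potassium sodium tartrate
Reagents that add atoms: none
Why: Partial reduction of a γ-lactone to the lactol; the aluminium hemiacetal is stable at low temperature and is not reduced further.

Step 5
Reactants: 7 3-O-allyl-2-O-(tert-butyldimethylsilyl)-D-threofuranose
Product: 8 3-O-allyl-D-threofuranose
Conditions: Bu4NF (1.2 equiv), AcOH (1.2 equiv), THF, 0 °C to rt
Reagents that add atoms: none
Why: Fluoride desilylation, buffered so that the lactol is not epimerised; it is done before any boron is present because allylboronates are at risk of fluoride-induced protodeboronation.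

Step 6
Reactants: 8 3-O-allyl-D-threofuranose
Product: 9 3-O-allyl-1,2-bis-O-(trimethylsilyl)-D-threofuranose
Conditions: Me3SiCl (2.5 equiv), Et3N, CH2Cl2, 0 °C
Reagents that add atoms: chlorotrimethylsilane, C[Si](C)(C)Cl
Why: Base-mediated silylation of both hydroxyls, with no acid present so that no cyclic acetal can form across the 1,2-diol; trimethylsilyl ethers withstand alkyllithiums at −78 °C yet are removed by the mildest acid.

Step 7
Reactants: 9 3-O-allyl-1,2-bis-O-(trimethylsilyl)-D-threofuranose; 10 2-isopropoxy-4,4,5,5-tetramethyl-1,3,2-dioxaborolane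
Product: 13 3-O-[(1Z)-3-(4,4,5,5-tetramethyl-1,3,2-dioxaborolan-2-yl)prop-1-en-1-yl]-1,2-bis-O-(trimethylsilyl)-D-threofuranose, via allyllithium 11 (not isolated), via borate complex 12 (not isolated)
Conditions: sec-BuLi (1.3 equiv), THF, −78 °C; then 10 (1.5 equiv), −78 to 0 °C; pH 7 buffer; used crude
Reagents that add atoms: 2-isopropoxy-4,4,5,5-tetramethyl-1,3,2-dioxaborolane (10), CC(C)OB1OC(C)(C)C(C)(C)O1
Why: Allyl ether α-lithiation followed by γ-borylation: sec-BuLi removes the allylic proton to give the oxygen-chelated Z allyllithium 11, the boron electrophile attacks the carbon remote from oxygen, and borate 12 expels isopropoxide. The chelate fixes the Z geometry of the γ-alkoxyallylboronate.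

Step 8
Reactants: 13 3-O-[(1Z)-3-(4,4,5,5-tetramethyl-1,3,2-dioxaborolan-2-yl)prop-1-en-1-yl]-1,2-bis-O-(trimethylsilyl)-D-threofuranose
Product: 17 (2S,3S,4R,5R)-2-ethenyl-5-(hydroxymethyl)oxolane-3,4-diol, via lactol 14 (not isolated), via hydroxy aldehyde 15 (not isolated), via borate ester 16 (not isolated)
Conditions: PPTS (5 mol%), MeOH (6 equiv), CH2Cl2, 0 °C; then Et3N (10 mol%), 0 °C to rt; evaporation from MeOH
Reagents that add atoms: none
Why: Proposed new method: catalytic acid and methanol remove both trimethylsilyl groups much faster than the Z-enol ether can react, lactol 14 ring-opens to the α-hydroxy aldehyde 15, and the allylboronate adds through a closed six-membered chair (Zimmerman–Traxler type) in which boron binds the carbonyl oxygen and the γ-carbon (C2) bonds to the aldehyde carbon (C3); methanolysis of borate 16 gives 17. The closest known reaction type is the intramolecular addition of γ-(ω-formylalkoxy)allylboronates and -stannanes to give 2-vinyl-3-hydroxy tetrahydropyrans and oxepanes; a five-membered, all-cis case is not known. The tetrahydrofuran closes in a 5-exo-trig mode, the O1–C7a–C3a tether spanning an axial position (O1 on C2) and an equatorial position (C3a on C3) of the chair as a cis-fused bicycle. The relative configuration of C2 and C3 is controlled by the enol ether geometry: the Z isomer places O1 axial, so the vinyl group and the C3 oxygen emerge cis on the ring. The sense of both new centres relative to C3a and C7a depends on which face of the forming ring carries the chair; because the nucleophile is tied to C7a, this is decided by the rotamer about C3–C3a, and the all-cis product needs the carbonyl oxygen syn to the C3a oxygen. A silyl ether on C3a would disfavour that rotamer (dipole repulsion, concave face), so the hydroxyl is left free: its O–H···O=C hydrogen bond holds this rotamer and activates the carbonyl, and the small hydroxyl and the free C7 hydroxymethyl are tolerated on the concave face. The step therefore needs Z integrity (from step 7), a closed transition state (inherent to the boronate) and syn-rotamer facial control (from the free α-hydroxyl); the last is the uncertain element.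

Step 9
Reactants: 17 (2S,3S,4R,5R)-2-ethenyl-5-(hydroxymethyl)oxolane-3,4-diol
Product: 18 3,4-O-isopropylidene acetal of 17
Conditions: 2,2-dimethoxypropane, CSA (cat.), acetone, rt
Reagents that add atoms: 2,2-dimethoxypropane, COC(C)(C)OC
Why: Acetonide formation under thermodynamic control; the cis-3,4-diol gives the five-membered dioxolane in preference to a six-membered ketal with the hydroxymethyl group, as in lyxofuranosides, so the primary alcohol is left as the only oxidisable position.

Step 10
Reactants: 18 3,4-O-isopropylidene acetal of 17
Product: 19 aldehyde at C7 of the acetonide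
Conditions: TEMPO (10 mol%), PhI(OAc)2 (1.2 equiv), CH2Cl2, rt; used crude
Reagents that add atoms: none
Why: Oxoammonium (TEMPO) oxidation with PhI(OAc)2 as terminal oxidant; it is neutral, stops at the aldehyde and leaves the α-stereocentre C7a untouched.

Step 11
Reactants: 19 aldehyde at C7 of the acetonide; 20 methyl (triphenylphosphoranylidene)acetate
Product: 21 methyl (Z)-enoate acetonide
Conditions: 20 (1.5 equiv), MeOH, 0 °C
Reagents that add atoms: methyl (triphenylphosphoranylidene)acetate (20), COC(=O)C=P(c1ccccc1)(c1ccccc1)c1ccccc1
Why: Wittig olefination with a stabilised ylide in methanol, the protic-solvent variant that turns α-alkoxy aldehydes into (Z)-enoates; no base is present, so C7a is not epimerised, and any E isomer cannot lactonise in step 12 and is separated there.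

Step 12
Reactants: 21 methyl (Z)-enoate acetonide
Product: 23 (2S,3R,3aR,7aR)-2-ethenyl-3-hydroxy-2,3,3a,7a-tetrahydro-5H-furo[3,2-b]pyran-5-one, via dihydroxy ester 22 (not isolated)
Conditions: TFA/H2O (9:1), 0 °C to rt
Reagents that add atoms: none
Why: Aqueous acid hydrolyses the acetonide, and the C3a hydroxyl, held cis and adjacent to the Z-enoate, closes the α,β-unsaturated δ-lactone by transesterification; the C3 hydroxyl could only form a bridged seven-membered ring and stays free.

Step 13
Reactants: 24 methyl (R)-lactate
Product: 25 methyl (2R)-2-[(tert-butyldimethylsilyl)oxy]propanoate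
Conditions: tBuMe2SiCl, imidazole, DMF, rt
Reagents that add atoms: tert-butyldimethylsilyl chloride, C[Si](C)(Cl)C(C)(C)C
Why: Silylation of the secondary alcohol; the bulky, non-chelating ether is what the Felkin-controlled addition of step 14 requires.

Step 14
Reactants: 25 methyl (2R)-2-[(tert-butyldimethylsilyl)oxy]propanoate; 26 vinylmagnesium bromide
Product: 28 (3S,4R)-4-[(tert-butyldimethylsilyl)oxy]pent-1-en-3-ol, via silyloxy aldehyde 27 (not isolated)
Conditions: iBu2AlH (1.05 equiv), Et2O, −78 °C; then CH2=CHMgBr (2 equiv), −78 to 0 °C
Reagents that add atoms: vinylmagnesium bromide (26), C=C[Mg]Br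
Why: One-pot half-reduction and Grignard addition; the aluminium hemiacetal releases aldehyde 27, which is trapped cold without isolation, so it is not racemised. The non-chelating silyloxy group directs the vinyl nucleophile by the Felkin–Anh model to the anti (3S) alcohol, and the minor syn isomer is removed by chromatography.

Step 15
Reactants: 28 (3S,4R)-4-[(tert-butyldimethylsilyl)oxy]pent-1-en-3-ol
Product: 29 (3S,4R)-4-[(tert-butyldimethylsilyl)oxy]pent-1-en-3-yl benzoate
Conditions: BzCl, pyridine, DMAP (cat.), CH2Cl2, 0 °C to rt
Reagents that add atoms: benzoyl chloride, O=C(Cl)c1ccccc1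
Why: Acylation of the allylic alcohol with nucleophilic catalysis; the carbinol centre is not affected.

Step 16
Reactants: 29 (3S,4R)-4-[(tert-butyldimethylsilyl)oxy]pent-1-en-3-yl benzoate
Product: 30 (3S,4R)-4-hydroxypent-1-en-3-yl benzoate
Conditions: HF·pyridine, pyridine/THF, 0 °C to rt
Reagents that add atoms: none
Why: Acidic fluoride desilylation; an acidic medium is chosen because a basic fluoride source could move the benzoate onto the freed neighbouring hydroxyl.

Step 17
Reactants: 30 (3S,4R)-4-hydroxypent-1-en-3-yl benzoate
Product: 31 (3S,4R)-4-acetoxypent-1-en-3-yl benzoate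
Conditions: Ac2O, pyridine, DMAP (cat.), CH2Cl2, rt
Reagents that add atoms: acetic anhydride, CC(=O)OC(C)=O
Why: Acetylation of the remaining secondary alcohol; the product is immediately a diester, so no acyl migration is possible.

Step 18
Reactants: 23 (2S,3R,3aR,7aR)-2-ethenyl-3-hydroxy-2,3,3a,7a-tetrahydro-5H-furo[3,2-b]pyran-5-one; 31 (3S,4R)-4-acetoxypent-1-en-3-yl benzoate
Product: 32 (2R,3S,4E)-2-acetoxy-5-[(2S,3R,3aR,7aR)-3-hydroxy-5-oxo-2,3,3a,7a-tetrahydro-5H-furo[3,2-b]pyran-2-yl]pent-4-en-3-yl benzoate
Conditions: 31 (3 equiv), second-generation Hoveyda–Grubbs catalyst RuCl2(H2IMes)(=CH-C6H4-2-OiPr) (10 mol%), CH2Cl2, 40 °C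
Reagents that add atoms: none
Why: Olefin cross-metathesis between two terminal, allylically oxygenated alkenes with partner 31 in excess; ethene is lost and the disubstituted alkene forms under thermodynamic control as the E isomer. The conjugated lactone alkene is electron-poor and cyclic and acts as a spectator.

## Compound list

1 | diethyl D-tartrate, diethyl (2S,3S)-2,3-dihydroxybutanedioate | CCOC(=O)[C@@H](O)[C@H](O)C(=O)OCC | starting material
2 | diethyl (2S,3S)-2-[(tert-butyldimethylsilyl)oxy]-3-hydroxybutanedioate | CCOC(=O)[C@@H](O[Si](C)(C)C(C)(C)C)[C@H](O)C(=O)OCC | intermediate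
3 | ethyl (2S,3R)-2-[(tert-butyldimethylsilyl)oxy]-3,4-dihydroxybutanoate | CCOC(=O)[C@@H](O[Si](C)(C)C(C)(C)C)[C@H](O)CO | intermediate (not isolated)
4 | 2-O-(tert-butyldimethylsilyl)-D-threono-1,4-lactone, (3S,4R)-3-[(tert-butyldimethylsilyl)oxy]-4-hydroxyoxolan-2-one | O=C1[C@@H](O[Si](C)(C)C(C)(C)C)[C@H](O)CO1 | intermediate
5 | allyl 2,2,2-trichloroacetimidate | C=CCOC(=N)C(Cl)(Cl)Cl | starting material
6 | 3-O-allyl-2-O-(tert-butyldimethylsilyl)-D-threono-1,4-lactone, (3S,4R)-3-[(tert-butyldimethylsilyl)oxy]-4-(prop-2-en-1-yloxy)oxolan-2-one | O=C1[C@@H](O[Si](C)(C)C(C)(C)C)[C@H](OCC=C)CO1 | intermediate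
7 | 3-O-allyl-2-O-(tert-butyldimethylsilyl)-D-threofuranose (both anomers) | OC1[C@@H](O[Si](C)(C)C(C)(C)C)[C@H](OCC=C)CO1 | intermediate
8 | 3-O-allyl-D-threofuranose (both anomers), (3S,4R)-4-(prop-2-en-1-yloxy)oxolane-2,3-diol | OC1[C@@H](O)[C@H](OCC=C)CO1 | intermediate
9 | 3-O-allyl-1,2-bis-O-(trimethylsilyl)-D-threofuranose (both anomers) | C[Si](C)(C)OC1[C@@H](O[Si](C)(C)C)[C@H](OCC=C)CO1 | intermediate
10 | 2-isopropoxy-4,4,5,5-tetramethyl-1,3,2-dioxaborolane | CC(C)OB1OC(C)(C)C(C)(C)O1 | starting material
11 | oxygen-chelated (Z)-allyllithium from 9, drawn as the γ-lithio enol ether | C[Si](C)(C)OC1[C@@H](O[Si](C)(C)C)[C@H](O/C=C\C[Li])CO1 | intermediate (not isolated)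
12 | lithium isopropoxy borate complex from 11 and 10 | C[Si](C)(C)OC1[C@@H](O[Si](C)(C)C)[C@H](O/C=C\C[B-]2(OC(C)C)OC(C)(C)C(C)(C)O2)CO1.[Li+] | intermediate (not isolated)
13 | 3-O-[(1Z)-3-(4,4,5,5-tetramethyl-1,3,2-dioxaborolan-2-yl)prop-1-en-1-yl]-1,2-bis-O-(trimethylsilyl)-D-threofuranose (both anomers) | C[Si](C)(C)OC1[C@@H](O[Si](C)(C)C)[C@H](O/C=C\CB2OC(C)(C)C(C)(C)O2)CO1 | intermediate
14 | 3-O-[(1Z)-3-(4,4,5,5-tetramethyl-1,3,2-dioxaborolan-2-yl)prop-1-en-1-yl]-D-threofuranose (lactol, both anomers) | OC1[C@@H](O)[C@H](O/C=C\CB2OC(C)(C)C(C)(C)O2)CO1 | intermediate (not isolated)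
15 | (2S,3R)-2,4-dihydroxy-3-{[(1Z)-3-(4,4,5,5-tetramethyl-1,3,2-dioxaborolan-2-yl)prop-1-en-1-yl]oxy}butanal, open form of 14 and precursor of the key step | O=C[C@@H](O)[C@@H](CO)O/C=C\CB1OC(C)(C)C(C)(C)O1 | intermediate (not isolated)
16 | pinacol borate ester of 17 at the C3 oxygen | C=C[C@@H]1O[C@H](CO)[C@H](O)[C@@H]1OB2OC(C)(C)C(C)(C)O2 | intermediate (not isolated)
17 | (2S,3S,4R,5R)-2-ethenyl-5-(hydroxymethyl)oxolane-3,4-diol, all-cis (oxolane C2, C3, C4, C5 are target C2, C3, C3a, C7a); product of the key step | C=C[C@@H]1O[C@H](CO)[C@H](O)[C@@H]1O | intermediate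
18 | 3,4-O-isopropylidene acetal of 17 (acetonide on the cis-diol at target C3/C3a, hydroxymethyl at C7a free) | C=C[C@@H]1O[C@H](CO)[C@@H]2OC(C)(C)O[C@H]12 | intermediate
19 | aldehyde from 18 (formyl group on C7a, all-cis acetonide) | C=C[C@@H]1O[C@H](C=O)[C@@H]2OC(C)(C)O[C@H]12 | intermediate
20 | methyl (triphenylphosphoranylidene)acetate | COC(=O)C=P(c1ccccc1)(c1ccccc1)c1ccccc1 | starting material
21 | methyl (2Z)-3-(C7a) prop-2-enoate of the all-cis vinyl acetonide (Z-enoate from 19) | C=C[C@@H]1O[C@H](/C=C\C(=O)OC)[C@@H]2OC(C)(C)O[C@H]12 | intermediate
22 | methyl (2Z)-3-[all-cis-5-ethenyl-3,4-dihydroxyoxolan-2-yl]prop-2-enoate (diol from 21) | C=C[C@@H]1O[C@H](/C=C\C(=O)OC)[C@H](O)[C@@H]1O | intermediate (not isolated)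
23 | (2S,3R,3aR,7aR)-2-ethenyl-3-hydroxy-2,3,3a,7a-tetrahydro-5H-furo[3,2-b]pyran-5-one | C=C[C@@H]1O[C@@H]2C=CC(=O)O[C@@H]2[C@@H]1O | intermediate
24 | methyl (R)-lactate | C[C@@H](O)C(=O)OC | starting material
25 | methyl (2R)-2-[(tert-butyldimethylsilyl)oxy]propanoate | C[C@@H](O[Si](C)(C)C(C)(C)C)C(=O)OC | intermediate
26 | vinylmagnesium bromide | C=C[Mg]Br | starting material
27 | (2R)-2-[(tert-butyldimethylsilyl)oxy]propanal | C[C@@H](O[Si](C)(C)C(C)(C)C)C=O | intermediate (not isolated)
28 | (3S,4R)-4-[(tert-butyldimethylsilyl)oxy]pent-1-en-3-ol (anti) | C[C@@H](O[Si](C)(C)C(C)(C)C)[C@@H](O)C=C | intermediate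
29 | (3S,4R)-4-[(tert-butyldimethylsilyl)oxy]pent-1-en-3-yl benzoate | C[C@@H](O[Si](C)(C)C(C)(C)C)[C@@H](OC(=O)c1ccccc1)C=C | intermediate
30 | (3S,4R)-4-hydroxypent-1-en-3-yl benzoate | C[C@@H](O)[C@@H](OC(=O)c1ccccc1)C=C | intermediate
31 | (3S,4R)-4-acetoxypent-1-en-3-yl benzoate | CC(=O)O[C@H](C)[C@@H](OC(=O)c1ccccc1)C=C | intermediate
32 | (2R,3S,4E)-2-acetoxy-5-[(2S,3R,3aR,7aR)-3-hydroxy-5-oxo-2,3,3a,7a-tetrahydro-5H-furo[3,2-b]pyran-2-yl]pent-4-en-3-yl benzoate | CC(=O)O[C@H](C)[C@H](/C=C/[C@@H]1O[C@@H]2C=CC(=O)O[C@@H]2[C@@H]1O)OC(=O)c1ccccc1 | target

## Step count and least certain steps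

- Total step count: 18.
- Longest linear sequence: 13 steps (steps 1–12 and 18) from diethyl D-tartrate 1.
- The side chain takes 5 steps (13–17) from methyl (R)-lactate 24.

**Step 8 (key step).**
- **Risk.** The most likely failure is poor facial selectivity: closure through the chair on the convex face, which would put the vinyl and C3 hydroxyl groups trans to the C3a and C7a substituents. The internal hydrogen bond may not outweigh the steric preference for the convex face, particularly if desilylation at the C3a oxygen lags behind opening of the lactol. Acid-induced loss of the enol ether before ring closure is a second risk.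
- **Fallback.** The fallback uses known C-glycoside chemistry and leaves the tartrate line. It sets out from vinylmagnesium bromide 26 and commercial 2,3-O-isopropylidene-D-lyxono-1,4-lactone F1, whose three ring substituents already have the all-cis arrangement of C3, C3a and C7a. Silylation of the primary alcohol (tBuPh2SiCl, imidazole) gives the 5-O-silyl lactone F2. Addition of 26 at −78 °C gives the vinyl hemiketal F3. Reduction with Et3SiH and BF3·OEt2 passes through the oxocarbenium ion, which takes hydride on the face opposite the acetonide and the silyloxymethyl group, so the vinyl group ends cis to both in the C-vinyl furanoside F4. Bu4NF removes the silyl group, and the sequence comes back to the route at 18.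

**Step 18 (cross-metathesis).**
- **Risk.** Slow turnover and catalyst decay are likely, because both alkenes are hindered and allylically oxygenated. Homodimerisation of 31 is a second risk.
- **Fallback.** The fallback replaces metathesis by carbonyl olefination. It sets out from 21 and comes back at 32. Lemieux–Johnson cleavage of the electron-richer terminal alkene (OsO4 cat., NaIO4, 2,6-lutidine) gives the C2 aldehyde F5. Wittig reaction with the stabilised acyl ylide (3R)-3-acetoxy-1-(triphenylphosphoranylidene)butan-2-one F6, made beforehand from commercial (R)-2-acetoxypropanoyl chloride and Ph3P=CH2, gives the (E)-enone F7. Corey–Bakshi–Shibata reduction with the (S)-methyl oxazaborolidine and catecholborane, the alkenyl group acting as the large substituent, should give the (S)-allylic alcohol F8. Benzoylation gives the benzoate acetonide F9, which under the conditions of step 12 loses the acetonide and lactonises to 32.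

**Step 7 (lithiation–borylation).**
- **Risk.** Attack of sec-BuLi at silicon of the anomeric silyl acetal would cause loss of the protecting group and ring opening. Incomplete allylic metalation is also possible.
- **Fallback.** The fallback changes the masking of the lactol. It sets out from 7. The anomeric hydroxyl is capped with 2-methoxypropene and PPTS as the acetone mixed ketal F10. Bu4NF frees the C3a hydroxyl to give the hydroxy ketal F11. Metalation with two equivalents of sec-BuLi, the hydroxyl riding as its lithium alkoxide, followed by 10 gives the hydroxy boronate F12. Catalytic PPTS in wet CH2Cl2 hydrolyses the ketal far faster than the enol ether and releases lactol 14, where the route is rejoined.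

**Step 14 (vinyl addition).**
- **Risk.** Facial selectivity may be only moderate, since Felkin–Anh control by a single silyloxy group is not strong. Partial epimerisation of the α-silyloxy aldehyde is possible if the mixture warms before the Grignard reagent has reacted.
- **Fallback.** The fallback reaches the anti benzoate by chelation control followed by inversion. It sets out from 24 and comes back at 30. Etherification with 4-methoxybenzyl trichloroacetimidate (acid cat.) gives methyl (R)-2-[(4-methoxybenzyl)oxy]propanoate F13. iBu2AlH gives the aldehyde F14. MgBr2·OEt2-mediated, chelation-controlled addition of 26 in CH2Cl2 gives the syn alcohol F15. A Mitsunobu reaction with benzoic acid inverts the carbinol and installs the benzoate in one step, giving the anti benzoate F16. DDQ removes the 4-methoxybenzyl group to give 30.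

## Further compounds

F1 | step 8 | 2,3-O-isopropylidene-D-lyxono-1,4-lactone | O=C1O[C@H](CO)[C@@H]2OC(C)(C)O[C@H]12
F2 | step 8 | 5-O-(tert-butyldiphenylsilyl)-2,3-O-isopropylidene-D-lyxono-1,4-lactone | O=C1O[C@H](CO[Si](c3ccccc3)(c3ccccc3)C(C)(C)C)[C@@H]2OC(C)(C)O[C@H]12
F3 | step 8 | vinyl hemiketal from F2 (both anomers) | C=CC1(O)O[C@H](CO[Si](c3ccccc3)(c3ccccc3)C(C)(C)C)[C@@H]2OC(C)(C)O[C@H]12
F4 | step 8 | tert-butyldiphenylsilyl ether of 18 (all-cis C-vinyl furanoside) | C=C[C@@H]1O[C@H](CO[Si](c3ccccc3)(c3ccccc3)C(C)(C)C)[C@@H]2OC(C)(C)O[C@H]12
F5 | step 18 | C2 aldehyde from 21 | O=C[C@@H]1O[C@H](/C=C\C(=O)OC)[C@@H]2OC(C)(C)O[C@H]12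
F6 | step 18 | (3R)-3-acetoxy-1-(triphenylphosphoranylidene)butan-2-one | CC(=O)O[C@H](C)C(=O)C=P(c1ccccc1)(c1ccccc1)c1ccccc1
F7 | step 18 | (E)-enone from F5 and F6 | CC(=O)O[C@H](C)C(=O)/C=C/[C@@H]1O[C@H](/C=C\C(=O)OC)[C@@H]2OC(C)(C)O[C@H]12
F8 | step 18 | (S)-allylic alcohol from F7 | CC(=O)O[C@H](C)[C@@H](O)/C=C/[C@@H]1O[C@H](/C=C\C(=O)OC)[C@@H]2OC(C)(C)O[C@H]12
F9 | step 18 | benzoate acetonide from F8 | CC(=O)O[C@H](C)[C@H](/C=C/[C@@H]1O[C@H](/C=C\C(=O)OC)[C@@H]2OC(C)(C)O[C@H]12)OC(=O)c1ccccc1
F10 | step 7 | 3-O-allyl-2-O-(tert-butyldimethylsilyl)-1-O-(2-methoxypropan-2-yl)-D-threofuranose | COC(C)(C)OC1[C@@H](O[Si](C)(C)C(C)(C)C)[C@H](OCC=C)CO1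
F11 | step 7 | 3-O-allyl-1-O-(2-methoxypropan-2-yl)-D-threofuranose | COC(C)(C)OC1[C@@H](O)[C@H](OCC=C)CO1
F12 | step 7 | 1-O-(2-methoxypropan-2-yl)-3-O-[(1Z)-3-(4,4,5,5-tetramethyl-1,3,2-dioxaborolan-2-yl)prop-1-en-1-yl]-D-threofuranose | COC(C)(C)OC1[C@@H](O)[C@H](O/C=C\CB2OC(C)(C)C(C)(C)O2)CO1
F13 | step 14 | methyl (2R)-2-[(4-methoxybenzyl)oxy]propanoate | C[C@@H](OCc1ccc(OC)cc1)C(=O)OC
F14 | step 14 | (2R)-2-[(4-methoxybenzyl)oxy]propanal | C[C@@H](OCc1ccc(OC)cc1)C=O
F15 | step 14 | (3R,4R)-4-[(4-methoxybenzyl)oxy]pent-1-en-3-ol (syn) | C[C@@H](OCc1ccc(OC)cc1)[C@H](O)C=C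
F16 | step 14 | (3S,4R)-4-[(4-methoxybenzyl)oxy]pent-1-en-3-yl benzoate (anti) | C[C@@H](OCc1ccc(OC)cc1)[C@@H](OC(=O)c1ccccc1)C=C
A1 | alternative 1 | furyl carbinol bearing the C2/C3 acetonide and the complete side chain | CC(=O)O[C@H](C)[C@H](/C=C/[C@@H]1OC(C)(C)O[C@H]1[C@@H](O)c1ccco1)OC(=O)c1ccccc1
A2 | alternative 1 | Achmatowicz pyranone lactol (anomeric mixture at C5) | CC(=O)O[C@H](C)[C@H](/C=C/[C@@H]1OC(C)(C)O[C@H]1[C@H]1OC(O)C=CC1=O)OC(=O)c1ccccc1
A3 | alternative 2 | endo,endo-3-[(tert-butyldimethylsilyl)oxy]-7-oxabicyclo[2.2.1]hept-5-en-2-yl acrylate | C1=C[C@H]2O[C@@H]1[C@@H](O[Si](C)(C)C(C)(C)C)[C@H]2OC(=O)C=C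
A4 | alternative 2 | 2-vinyl-3-silyloxy furopyranone core | C=C[C@@H]1O[C@@H]2C=CC(=O)O[C@@H]2[C@@H]1O[Si](C)(C)C(C)(C)C
A5 | alternative 3 | β,γ-unsaturated lactone with free C2 and C3 hydroxyls and the complete side chain | CC(=O)O[C@H](C)[C@H](/C=C/[C@H](O)[C@@H](O)[C@H]1OC(=O)CC=C1)OC(=O)c1ccccc1
A6 | alternative 3 | 7-iodo-6,7-dihydro bicyclic lactone | CC(=O)O[C@H](C)[C@H](/C=C/[C@@H]1O[C@@H]2[C@@H](I)CC(=O)O[C@@H]2[C@@H]1O)OC(=O)c1ccccc1
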